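**Plan**
- Retrosynthesis: the free phenol is masked as a benzyl ether and the C3–H bond is traced back to a C3–CO2Et group. The C3–CH2Ar bond and the aryl–CH2 bond of the C4 arm are then cut together, which leads to an aryl Grignard reagent, 3,4,5-trimethoxybenzyl bromide and a cyclopropane-fused lactone. That lactone is cut into (R)-epichlorohydrin and diethyl malonate.
- Enabling feature: C4 carries a CH2–aryl arm and sits between C3 and the C5 OCH2. The arm CH2, C4, C5 and C3 correspond to the cyclopropane CH2 (C6), the bridgehead CH (C5), the OCH2 (C4) and the doubly activated carbon (C1) of a 3-oxabicyclo[3.1.0]hexan-2-one 1-carboxylate.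
- Forward order: the lactone ring and the cyclopropane arise together in step 1. The three-membered ring is then opened by the aryl nucleophile and the resulting enolate is benzylated in the same flask. The extra ester is removed and the phenol is freed last.
- Stereochemistry: C4 comes from (R)-epichlorohydrin (one inversion in step 1, untouched afterwards). C3 is set by equilibration to the trans lactone after the ester is lost.

Key step: step 4

Remark: the target is read as the (3R,4R)-trans lactone (ring numbering O1, C2 = carbonyl, C3, C4, C5). The Grignard solution is counted as a step of its own.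

**Step 1**
Reactants: 1 (R)-epichlorohydrin; 2 diethyl malonate
Product: 3 ethyl (1S,5R)-2-oxo-3-oxabicyclo[3.1.0]hexane-1-carboxylate
Conditions: NaOEt (1.0 equiv), EtOH, rt then reflux
Reagents that add atoms: none
Why: In this tandem malonate alkylation the malonate anion opens the epoxide at its CH2 end, the alkoxide displaces chloride to give a transposed epoxide, a second deprotonation leads to 3-exo-tet opening at the epoxide CH with inversion (cyclopropane), and the freed alkoxide lactonises onto the cis ester, so C5 derives from the epichlorohydrin stereocentre and C1 follows from the obligatory cis ring fusion.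

**Step 2**
Reactants: 4 4-bromo-2,6-dimethoxyphenol
Product: 5 2-(benzyloxy)-5-bromo-1,3-dimethoxybenzene
Conditions: BnBr, K2CO3, DMF, 60 °C
Reagents that add atoms: benzyl bromide, BrCc1ccccc1
Why: Williamson ether synthesis of the phenoxide with a benzylic bromide masks the acidic OH, which would otherwise quench the Grignard reagent, as an ether that hydrogenolysis removes at the end.

**Step 3**
Reactants: 5 2-(benzyloxy)-5-bromo-1,3-dimethoxybenzene
Product: 6 [4-(benzyloxy)-3,5-dimethoxyphenyl]magnesium bromide (titrated THF solution, used directly)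
Conditions: Mg turnings, I2 (cat.), THF, 45 °C
Reagents that add atoms: magnesium, [Mg]
Why: Grignard reagent formation by insertion of magnesium into the aryl C–Br bond is routine for alkoxy-substituted aryl bromides, and the benzyl and methyl ethers are inert to it.

**Step 4**
Reactants: 3 ethyl (1S,5R)-2-oxo-3-oxabicyclo[3.1.0]hexane-1-carboxylate; 6 [4-(benzyloxy)-3,5-dimethoxyphenyl]magnesium bromide; 7 3,4,5-trimethoxybenzyl bromide
Product: 9 ethyl (3R,4R)-4-[4-(benzyloxy)-3,5-dimethoxybenzyl]-2-oxo-3-(3,4,5-trimethoxybenzyl)tetrahydrofuran-3-carboxylate (the two arylmethyl groups trans), via bromomagnesium lactone enolate 8 (not isolated)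
Conditions: 6 (1.15 equiv), CuI (10 mol %), THF, −30 °C; then DMPU, 7 (1.5 equiv), −30 °C to rt; aq. NH4Cl
Reagents that add atoms: none
Why: Transmetalation of 6 to CuI should give an aryl cuprate of monovalent copper that attacks the unsubstituted cyclopropane carbon C6 of 3 in an SN2-like homoconjugate addition, breaking the strained C1–C6 bond and leaving the chelated enolate 8, which, once DMPU has loosened the magnesium chelate, is C-benzylated by 7 in an SN2 step. The closest known reactions are the CuI-catalysed Grignard opening of this same bicyclic lactone and of cyclopropane-1,1-diesters, and the alkylation of 3-alkoxycarbonyl butyrolactone enolates with benzylic halides; the step runs these two in one flask. No ring is closed: the three-membered ring is opened and the lactone is kept. The new quaternary centre C3 is set by approach of 7 to the enolate face anti to the C4 arylmethyl group, whereas C4 takes no part in either bond formation and keeps the configuration fixed in step 1. The selectivity needed is attack at C6 in preference to C5 or the two carbonyl groups, and it is secured by the geminal lactone and ester acceptors on C1 (which polarise the C1–C6 bond and stabilise the departing enolate), by C6 being the only unhindered CH2 of the ring, and by the soft cuprate at low temperature. The facial selectivity at C3 is not critical, because that centre is set anew in step 5.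

**Step 5**
Reactants: 9 ethyl (3R,4R)-4-[4-(benzyloxy)-3,5-dimethoxybenzyl]-2-oxo-3-(3,4,5-trimethoxybenzyl)tetrahydrofuran-3-carboxylate
Product: 11 (3R,4R)-4-[4-(benzyloxy)-3,5-dimethoxybenzyl]-3-(3,4,5-trimethoxybenzyl)dihydrofuran-2(3H)-one, via cis lactone 10 (not isolated)
Conditions: LiCl (3 equiv), H2O (2 equiv), DMSO, 150 °C; cool to 60 °C, DBU (0.5 equiv), same flask; aq. HCl work-up
Reagents that add atoms: none
Why: In this Krapcho dealkoxycarbonylation chloride dealkylates the ethyl ester, the β-carbonyl carboxylate loses CO2 and water protonates the lactone enolate to give both C3 epimers, after which soft enolisation by LiCl and DBU should equilibrate the cis epimer 10 to the more stable trans lactone 11 while the non-acidic C4 stays R.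

**Step 6**
Reactants: 11 (3R,4R)-4-[4-(benzyloxy)-3,5-dimethoxybenzyl]-3-(3,4,5-trimethoxybenzyl)dihydrofuran-2(3H)-one
Product: 12 (3R,4R)-4-(4-hydroxy-3,5-dimethoxybenzyl)-3-(3,4,5-trimethoxybenzyl)dihydrofuran-2(3H)-one (target)
Conditions: H2 (1 atm), 10% Pd/C, EtOAc–EtOH, rt
Reagents that add atoms: none
Why: Hydrogenolysis of the aryl benzyl ether over Pd/C is neutral, so the lactone, the aryl methyl ethers and both stereocentres should be unaffected.

**Compound list**
1 | (R)-epichlorohydrin, (2R)-2-(chloromethyl)oxirane | ClC[C@H]1CO1 | starting material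
2 | diethyl malonate | CCOC(=O)CC(=O)OCC | starting material
3 | ethyl (1S,5R)-2-oxo-3-oxabicyclo[3.1.0]hexane-1-carboxylate | CCOC(=O)[C@]12C[C@H]1COC2=O | intermediate
4 | 4-bromo-2,6-dimethoxyphenol | COc1cc(Br)cc(OC)c1O | starting material
5 | 2-(benzyloxy)-5-bromo-1,3-dimethoxybenzene | COc1cc(Br)cc(OC)c1OCc1ccccc1 | intermediate
6 | [4-(benzyloxy)-3,5-dimethoxyphenyl]magnesium bromide | COc1cc([Mg]Br)cc(OC)c1OCc1ccccc1 | intermediate
7 | 3,4,5-trimethoxybenzyl bromide | COc1cc(CBr)cc(OC)c1OC | starting material
8 | bromomagnesium enolate of ethyl (4R)-4-[4-(benzyloxy)-3,5-dimethoxybenzyl]-2-oxotetrahydrofuran-3-carboxylate | COc1cc(C[C@H]2COC(O[Mg]Br)=C2C(=O)OCC)cc(OC)c1OCc1ccccc1 | intermediate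
9 | ethyl (3R,4R)-4-[4-(benzyloxy)-3,5-dimethoxybenzyl]-2-oxo-3-(3,4,5-trimethoxybenzyl)tetrahydrofuran-3-carboxylate | COc1cc(C[C@H]2COC(=O)[C@]2(C(=O)OCC)Cc2cc(OC)c(OC)c(OC)c2)cc(OC)c1OCc1ccccc1 | intermediate
10 | (3S,4R)-4-[4-(benzyloxy)-3,5-dimethoxybenzyl]-3-(3,4,5-trimethoxybenzyl)dihydrofuran-2(3H)-one (cis epimer) | COc1cc(C[C@H]2COC(=O)[C@H]2Cc2cc(OC)c(OC)c(OC)c2)cc(OC)c1OCc1ccccc1 | intermediate
11 | (3R,4R)-4-[4-(benzyloxy)-3,5-dimethoxybenzyl]-3-(3,4,5-trimethoxybenzyl)dihydrofuran-2(3H)-one (trans) | COc1cc(C[C@H]2COC(=O)[C@@H]2Cc2cc(OC)c(OC)c(OC)c2)cc(OC)c1OCc1ccccc1 | intermediate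
12 | (3R,4R)-4-(4-hydroxy-3,5-dimethoxybenzyl)-3-(3,4,5-trimethoxybenzyl)dihydrofuran-2(3H)-one | COc1cc(C[C@H]2COC(=O)[C@@H]2Cc2cc(OC)c(OC)c(OC)c2)cc(OC)c1O | target

**Totals**
Total step count: 6.
Longest linear sequence: 5 steps (steps 2, 3, 4, 5 and 6, from 4).

**Steps most likely to fail**

Step 4. The C-benzylation of the tightly chelated magnesium enolate may be slow, so that copper-mediated coupling of surplus Grignard reagent with the benzylic bromide, or simple protonation on work-up, takes over. The fallback separates the two bond formations. It sets out from enolate 8, which is quenched with dilute HCl to isolate ethyl (3S,4R)-4-[4-(benzyloxy)-3,5-dimethoxybenzyl]-2-oxotetrahydrofuran-3-carboxylate F1 (the C3 centre is labile; the trans form is shown). This β-dicarbonyl compound is then alkylated as its caesium enolate with 7 (Cs2CO3, DMF, rt), and the route is rejoined at 9.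

Step 5. Chloride dealkylation of the ethyl ester may be sluggish, or the equilibration at C3 may stay incomplete. The fallback sets out from 9 and uses saponification and thermal decarboxylation instead. KOH in aqueous EtOH at reflux hydrolyses the ester and opens the lactone to dipotassium 2-[(2R)-1-(4-benzyloxy-3,5-dimethoxyphenyl)-3-hydroxypropan-2-yl]-2-(3,4,5-trimethoxybenzyl)propanedioate F2. Acidification with HCl recloses the ring to (4R)-4-[4-(benzyloxy)-3,5-dimethoxybenzyl]-2-oxo-3-(3,4,5-trimethoxybenzyl)tetrahydrofuran-3-carboxylic acid F3 (either C3 epimer). Heating F3 in toluene at 110 °C should expel CO2 to give a mixture of 10 and 11, and DBU in the same solvent should converge it on 11, where the route is rejoined.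

Step 3. Magnesium insertion into the electron-rich, flanked aryl bromide may start slowly and be accompanied by homocoupling. The fallback sets out from 5 and uses halogen–lithium exchange (n-BuLi, THF, −78 °C) to give [4-(benzyloxy)-3,5-dimethoxyphenyl]lithium F4. Transmetalation with MgBr2·OEt2 at −78 °C to 0 °C then gives the Grignard reagent, and the route is rejoined at 6.

**Further compounds**
F1 | step 4 | ethyl (3S,4R)-4-[4-(benzyloxy)-3,5-dimethoxybenzyl]-2-oxotetrahydrofuran-3-carboxylate | COc1cc(C[C@H]2COC(=O)[C@@H]2C(=O)OCC)cc(OC)c1OCc1ccccc1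
F2 | step 5 | dipotassium 2-[(2R)-1-(4-benzyloxy-3,5-dimethoxyphenyl)-3-hydroxypropan-2-yl]-2-(3,4,5-trimethoxybenzyl)propanedioate | COc1cc(C[C@@H](CO)C(Cc2cc(OC)c(OC)c(OC)c2)(C(=O)[O-])C(=O)[O-])cc(OC)c1OCc1ccccc1.[K+].[K+]
F3 | step 5 | (4R)-4-[4-(benzyloxy)-3,5-dimethoxybenzyl]-2-oxo-3-(3,4,5-trimethoxybenzyl)tetrahydrofuran-3-carboxylic acid (C3 epimers) | COc1cc(C[C@H]2COC(=O)C2(C(=O)O)Cc2cc(OC)c(OC)c(OC)c2)cc(OC)c1OCc1ccccc1
F4 | step 3 | [4-(benzyloxy)-3,5-dimethoxyphenyl]lithium | [Li]c1cc(OC)c(OCc2ccccc2)c(OC)c1
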